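**Plan**

Labels: cyclohexanone C1 (C=O), C2 (CHMe), C3 (quaternary), C4 (CHMe), C5, C6; side chain C5' (CH2 on C3), C4' (carbinol), C3'(Me)=C2', C1' (CH2 on the quinone).
Cuts: quinone back to a resorcinol (oxidation last); C2'=C3' (cross-metathesis); C3'–C4' (Grignard on a Weinreb amide); C2–C3 (ring closure).
Enabling feature: C2 is alpha to the C1 carbonyl and C3 is beta to C4', and the C4 methyl is cis to the C5' arm. The C4-methyl carbon and C4' can therefore be tied through oxygen into a delta-lactone (O, C4', C5', C3, C4, CH2) whose C3=C5' bond is the acceptor; C1 is carried as a 2-vinyl-1,3-dioxolane.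
Forward: ene reaction, lipase acylation and metathesis give lactone ring B; zinc acylation and ketalization add C6–C1–C2; a hydrogen-atom-transfer radical cyclization closes carbocycle ring A (C2–C3); ring B is opened and its CH2O reduced to the C4 methyl; chain and arene are joined; deprotection and oxidation give the quinone.
Stereochemistry: C4 from the enzymatic resolution; C3 and C2 from the key step (forced cis ring fusion, chair transition state); C4' from CBS reduction; the E alkene from thermodynamic control in the cross-metathesis.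

Key step: step 6

Remark (assumption): the lipase is assumed to acylate the (S)-enantiomer of alcohol 2 faster; this sense is not established for this substrate and would have to be confirmed (the fallback for step 2 does not depend on it).

**Route**

Step 1
Reactants: 1 5-bromo-2-methylpent-2-ene
Product: 2 racemic 2-(2-bromoethyl)-3-methylbut-3-en-1-ol
Conditions: (CH2O)n, Me2AlCl, CH2Cl2, 0 °C to rt
Reagents that add atoms: formaldehyde (from paraformaldehyde), C=O
Why: Me2AlCl-promoted carbonyl-ene reaction in which formaldehyde should bond to the less substituted alkene carbon and take an allylic hydrogen from a geminal methyl group, giving the isopropenyl homoallylic alcohol with the future C4 as a racemic stereocentre.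

Step 2
Reactants: 2 racemic 2-(2-bromoethyl)-3-methylbut-3-en-1-ol
Product: 3 (2S)-2-(2-bromoethyl)-3-methylbut-3-en-1-yl prop-2-enoate
Conditions: Burkholderia cepacia lipase (immobilised), vinyl acrylate, BHT (trace), t-BuOMe, 30 °C, stopped near half conversion
Reagents that add atoms: vinyl acrylate, C=CC(=O)OC=C
Why: lipase-catalysed kinetic resolution by irreversible transesterification, in which the enzyme should acylate the (S)-alcohol faster (assumed sense), so that the C4 stereocentre is set and the acrylate for ring closure is installed in one operation, 2 being used without storage because it could close to a tetrahydrofuran.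

Step 3
Reactants: 3 (2S)-2-(2-bromoethyl)-3-methylbut-3-en-1-yl prop-2-enoate
Product: 4 (5S)-5-(2-bromoethyl)-4-methyl-5,6-dihydro-2H-pyran-2-one
Conditions: second-generation Grubbs catalyst (5 mol%), CH2Cl2 (high dilution), 40 °C
Reagents that add atoms: none
Why: ring-closing metathesis of an acrylate with a 1,1-disubstituted alkene should close the six-membered unsaturated lactone (ring B) with the trisubstituted C3=C5' bond, leaving the stereocentre and the alkyl bromide untouched.

Step 4
Reactants: 4 (5S)-5-(2-bromoethyl)-4-methyl-5,6-dihydro-2H-pyran-2-one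
Product: 7 (5S)-4-methyl-5-(3-oxopent-4-en-1-yl)-5,6-dihydro-2H-pyran-2-one, via alkylzinc bromide 5 (not isolated), via beta-chloro ketone 6 (not isolated)
Conditions: Zn dust, LiCl, THF, 50 °C; Pd(PPh3)4 (5 mol%), ClCH2CH2COCl, 0 °C to rt; Et3N, rt
Reagents that add atoms: 3-chloropropanoyl chloride, O=C(Cl)CCCl
Why: zinc insertion into the primary C–Br bond, Negishi acylation under zerovalent palladium catalysis and E1cB loss of HCl should give the vinyl ketone without any strongly basic or nucleophilic reagent that could attack the lactone or its gamma-CH.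

Step 5
Reactants: 7 (5S)-4-methyl-5-(3-oxopent-4-en-1-yl)-5,6-dihydro-2H-pyran-2-one
Product: 8 (5S)-5-[2-(2-ethenyl-1,3-dioxolan-2-yl)ethyl]-4-methyl-5,6-dihydro-2H-pyran-2-one
Conditions: TMSOCH2CH2OTMS, TMSOTf (cat.), CH2Cl2, −78 °C; pyridine
Reagents that add atoms: 1,2-bis(trimethylsilyloxy)ethane, C[Si](C)(C)OCCO[Si](C)(C)C
Why: Noyori ketalization under aprotic TMSOTf catalysis should convert the enone carbonyl into the dioxolane without conjugate addition or double-bond shift, while the lactone carbonyl does not react.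

Step 6
Reactants: 8 (5S)-5-[2-(2-ethenyl-1,3-dioxolan-2-yl)ethyl]-4-methyl-5,6-dihydro-2H-pyran-2-one
Product: 9 (4aS,5R,8aS)-4a,5-dimethylhexahydro-1H-spiro[isochromene-6,2'-[1,3]dioxolan]-3(4H)-one (cis-fused; the two methyl groups cis)
Conditions: Fe(acac)3 (0.3 equiv), PhSiH3, EtOH with ethylene glycol as cosolvent, 60 °C, degassed
Reagents that add atoms: none
Why: The iron hydride formed from Fe(acac)3 and PhSiH3 transfers a hydrogen atom to the terminal carbon of the vinyl group (completing the C2 methyl), and the resulting secondary radical at C2 adds to C3, the beta-carbon of the unsaturated lactone, after which the alpha-lactone radical is reduced and protonated by the solvent. The closest known reaction type is the iron-catalysed reductive olefin coupling (metal-hydride hydrogen atom transfer followed by Giese addition), used here intramolecularly. Ring A closes in the 6-exo-trig mode, C5' staying outside the new ring. C3 is controlled by the tether: the three-atom chain hangs from C4, next to the attacked carbon, so the radical can only reach the lactone face on which the chain lies and the bicycle must be cis-fused, which places the C3 methyl trans to the C4 CH2O arm. C2 is controlled by the chair-like transition state, in which its methyl group takes the equatorial position away from the pseudo-axial C4–CH2O bond and so should end cis to the C3 methyl. The step needs hydrogen atom transfer to the vinyl group rather than to the conjugated lactone alkene (the monosubstituted, non-conjugated alkene should react first) and 6-exo rather than 7-endo closure (secured by the polarity match of the nucleophilic radical with the beta-carbon), and the dioxolane keeps C2 from epimerizing afterwards.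

Step 7
Reactants: 9 (4aS,5R,8aS)-4a,5-dimethylhexahydro-1H-spiro[isochromene-6,2'-[1,3]dioxolan]-3(4H)-one
Product: 10 2-[(6R,7S,8S)-8-(hydroxymethyl)-6,7-dimethyl-1,4-dioxaspiro[4.5]decan-7-yl]-N-methoxy-N-methylacetamide
Conditions: Me3Al, MeNH(OMe)·HCl, CH2Cl2, 0 °C to rt
Reagents that add atoms: N,O-dimethylhydroxylamine hydrochloride, CNOC.Cl
Why: Weinreb aminolysis of the lactone by the aluminium amide made in the flask should open ring B at the acyl–oxygen bond and free the primary alcohol, leaving the dioxolane and the three stereocentres untouched.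

Step 8
Reactants: 10 2-[(6R,7S,8S)-8-(hydroxymethyl)-6,7-dimethyl-1,4-dioxaspiro[4.5]decan-7-yl]-N-methoxy-N-methylacetamide
Product: 11 2-[(6R,7R,8S)-8-(iodomethyl)-6,7-dimethyl-1,4-dioxaspiro[4.5]decan-7-yl]-N-methoxy-N-methylacetamide
Conditions: I2, PPh3, imidazole, CH2Cl2, 0 °C to rt
Reagents that add atoms: iodine, II
Why: Appel-type iodination should convert the primary alcohol into the iodide by SN2 at a CH2 group, so no stereocentre is involved (the descriptor at C7 changes by priority only), and immediate use of 10 avoids relactonization.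

Step 9
Reactants: 11 2-[(6R,7R,8S)-8-(iodomethyl)-6,7-dimethyl-1,4-dioxaspiro[4.5]decan-7-yl]-N-methoxy-N-methylacetamide
Product: 12 N-methoxy-N-methyl-2-[(6R,7S,8S)-6,7,8-trimethyl-1,4-dioxaspiro[4.5]decan-7-yl]acetamide
Conditions: Bu3SnH, azobisisobutyronitrile (cat.), toluene, 80 °C
Reagents that add atoms: none
Why: radical chain dehalogenation should reduce the primary iodide to the C4 methyl group, there being no alkene or weak C–H bond within reach of the intermediate primary radical.

Step 10
Reactants: 12 N-methoxy-N-methyl-2-[(6R,7S,8S)-6,7,8-trimethyl-1,4-dioxaspiro[4.5]decan-7-yl]acetamide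
Product: 13 3-methyl-1-[(6R,7S,8S)-6,7,8-trimethyl-1,4-dioxaspiro[4.5]decan-7-yl]but-3-en-2-one
Conditions: CH2=C(CH3)MgBr, THF, 0 °C; aq. NH4Cl
Reagents that add atoms: isopropenylmagnesium bromide, C=C(C)[Mg]Br
Why: Grignard addition to a Weinreb amide should stop at the ketone through the stable magnesium chelate, putting C4' and C3' in place as an isopropenyl ketone.

Step 11
Reactants: 14 orcinol (5-methylbenzene-1,3-diol)
Product: 15 4-chloro-5-methylbenzene-1,3-diol
Conditions: SO2Cl2 (1 equiv), Et2O, 0 °C
Reagents that add atoms: sulfuryl chloride, ClS(Cl)(=O)=O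
Why: electrophilic aromatic chlorination with one equivalent of reagent should occur para to one hydroxyl group and next to the methyl group, rather than at the more crowded position between the two hydroxyl groups.

Step 12
Reactants: 15 4-chloro-5-methylbenzene-1,3-diol
Product: 16 4-chloro-1,3-bis(methoxymethoxy)-5-methylbenzene
Conditions: MOMCl, iPr2NEt, CH2Cl2, 0 °C to rt
Reagents that add atoms: chloromethyl methyl ether, COCCl
Why: O-alkylation of both phenols protects them and provides the two directing groups for the metalation that follows.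

Step 13
Reactants: 16 4-chloro-1,3-bis(methoxymethoxy)-5-methylbenzene
Product: 18 2-allyl-4-chloro-1,3-bis(methoxymethoxy)-5-methylbenzene, via aryllithium 17 (not isolated)
Conditions: n-BuLi, THF, 0 °C; CuBr·SMe2 (10 mol%), allyl bromide, −78 °C to rt
Reagents that add atoms: allyl bromide, C=CCBr
Why: directed ortho-metalation at the position flanked by both OMOM groups, then copper-catalysed allylation of the aryllithium, should place the allyl group between the two oxygens.

Step 14
Reactants: 13 3-methyl-1-[(6R,7S,8S)-6,7,8-trimethyl-1,4-dioxaspiro[4.5]decan-7-yl]but-3-en-2-one, 18 2-allyl-4-chloro-1,3-bis(methoxymethoxy)-5-methylbenzene (excess)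
Product: 19 (3E)-5-[3-chloro-2,6-bis(methoxymethoxy)-4-methylphenyl]-3-methyl-1-[(6R,7S,8S)-6,7,8-trimethyl-1,4-dioxaspiro[4.5]decan-7-yl]pent-3-en-2-one
Conditions: second-generation Hoveyda–Grubbs catalyst (5 mol%), 1,4-benzoquinone (10 mol%), CH2Cl2, 40 °C
Reagents that add atoms: none
Why: olefin cross-metathesis between a terminal allyl arene and the 1,1-disubstituted enone should give the trisubstituted enone as the thermodynamically favoured E isomer (aryl-CH2 trans to the carbonyl), with benzoquinone suppressing double-bond migration.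

Step 15
Reactants: 19 (3E)-5-[3-chloro-2,6-bis(methoxymethoxy)-4-methylphenyl]-3-methyl-1-[(6R,7S,8S)-6,7,8-trimethyl-1,4-dioxaspiro[4.5]decan-7-yl]pent-3-en-2-one
Product: 20 (2S,3E)-5-[3-chloro-2,6-bis(methoxymethoxy)-4-methylphenyl]-3-methyl-1-[(6R,7S,8S)-6,7,8-trimethyl-1,4-dioxaspiro[4.5]decan-7-yl]pent-3-en-2-ol
Conditions: (R)-2-methyl-CBS-oxazaborolidine [(R)-1-methyl-3,3-diphenyltetrahydro-1H,3H-pyrrolo[1,2-c][1,3,2]oxazaborole] (20 mol%), BH3·THF, THF, −30 °C; MeOH
Reagents that add atoms: none
Why: Corey–Bakshi–Shibata reduction, in which the alkenyl group should act as the large and the CH2 group as the small substituent, so that the (R)-catalyst delivers hydride to the face giving the (S)-allylic alcohol at C4' (reagent control).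

Step 16
Reactants: 20 (2S,3E)-5-[3-chloro-2,6-bis(methoxymethoxy)-4-methylphenyl]-3-methyl-1-[(6R,7S,8S)-6,7,8-trimethyl-1,4-dioxaspiro[4.5]decan-7-yl]pent-3-en-2-ol
Product: 21 (2R,3S,4S)-3-[(2S,3E)-5-(3-chloro-2,6-dihydroxy-4-methylphenyl)-2-hydroxy-3-methylpent-3-en-1-yl]-2,3,4-trimethylcyclohexan-1-one
Conditions: 2 M HCl, THF/H2O, rt
Reagents that add atoms: water, O
Why: mild aqueous acid should hydrolyse the dioxolane and both aryl MOM acetals in one operation, room temperature and short contact being chosen to spare the allylic alcohol and the C2 stereocentre next to the freed ketone.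

Step 17
Reactants: 21 (2R,3S,4S)-3-[(2S,3E)-5-(3-chloro-2,6-dihydroxy-4-methylphenyl)-2-hydroxy-3-methylpent-3-en-1-yl]-2,3,4-trimethylcyclohexan-1-one
Product: 22 2-chloro-5-hydroxy-6-[(2E,4S)-4-hydroxy-3-methyl-5-[(1S,2R,6S)-1,2,6-trimethyl-3-oxocyclohexyl]pent-2-en-1-yl]-3-methylcyclohexa-2,5-diene-1,4-dione
Conditions: (KSO3)2NO, KH2PO4 buffer, acetone/H2O, rt
Reagents that add atoms: potassium nitrosodisulfonate, [K+].[K+].[O]N(S(=O)(=O)[O-])S(=O)(=O)[O-]
Why: Teuber oxidation, in which the nitrosodisulfonate radical should oxidise the resorcinol at its only free ring position (para to the hydroxyl next to chlorine) to the 2-hydroxy-1,4-benzoquinone, a reagent to which alcohol, ketone and alkene are inert.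

**Compound list**

1 | 5-bromo-2-methylpent-2-ene | CC(C)=CCCBr | starting material
2 | racemic 2-(2-bromoethyl)-3-methylbut-3-en-1-ol | OCC(CCBr)C(C)=C | intermediate
3 | (2S)-2-(2-bromoethyl)-3-methylbut-3-en-1-yl prop-2-enoate | C=CC(=O)OC[C@@H](CCBr)C(C)=C | intermediate
4 | (5S)-5-(2-bromoethyl)-4-methyl-5,6-dihydro-2H-pyran-2-one | O=C1OC[C@@H](CCBr)C(C)=C1 | intermediate
5 | bromo{2-[(3S)-4-methyl-6-oxo-3,6-dihydro-2H-pyran-3-yl]ethyl}zinc | O=C1OC[C@@H](CC[Zn]Br)C(C)=C1 | intermediate
6 | (5S)-5-(5-chloro-3-oxopentyl)-4-methyl-5,6-dihydro-2H-pyran-2-one | O=C1OC[C@@H](CCC(=O)CCCl)C(C)=C1 | intermediate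
7 | (5S)-4-methyl-5-(3-oxopent-4-en-1-yl)-5,6-dihydro-2H-pyran-2-one | O=C1OC[C@@H](CCC(=O)C=C)C(C)=C1 | intermediate
8 | (5S)-5-[2-(2-ethenyl-1,3-dioxolan-2-yl)ethyl]-4-methyl-5,6-dihydro-2H-pyran-2-one | O=C1OC[C@@H](CCC2(C=C)OCCO2)C(C)=C1 | intermediate
9 | (4aS,5R,8aS)-4a,5-dimethylhexahydro-1H-spiro[isochromene-6,2'-[1,3]dioxolan]-3(4H)-one | O=C1C[C@@]2(C)[C@@H](CO1)CCC3(OCCO3)[C@@H]2C | intermediate
10 | 2-[(6R,7S,8S)-8-(hydroxymethyl)-6,7-dimethyl-1,4-dioxaspiro[4.5]decan-7-yl]-N-methoxy-N-methylacetamide | CON(C)C(=O)C[C@@]1(C)[C@@H](CO)CCC2(OCCO2)[C@@H]1C | intermediate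
11 | 2-[(6R,7R,8S)-8-(iodomethyl)-6,7-dimethyl-1,4-dioxaspiro[4.5]decan-7-yl]-N-methoxy-N-methylacetamide | CON(C)C(=O)C[C@@]1(C)[C@@H](CI)CCC2(OCCO2)[C@@H]1C | intermediate
12 | N-methoxy-N-methyl-2-[(6R,7S,8S)-6,7,8-trimethyl-1,4-dioxaspiro[4.5]decan-7-yl]acetamide | CON(C)C(=O)C[C@@]1(C)[C@@H](C)CCC2(OCCO2)[C@@H]1C | intermediate
13 | 3-methyl-1-[(6R,7S,8S)-6,7,8-trimethyl-1,4-dioxaspiro[4.5]decan-7-yl]but-3-en-2-one | C=C(C)C(=O)C[C@@]1(C)[C@@H](C)CCC2(OCCO2)[C@@H]1C | intermediate
14 | orcinol (5-methylbenzene-1,3-diol) | Cc1cc(O)cc(O)c1 | starting material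
15 | 4-chloro-5-methylbenzene-1,3-diol | Cc1cc(O)cc(O)c1Cl | intermediate
16 | 4-chloro-1,3-bis(methoxymethoxy)-5-methylbenzene | COCOc1cc(C)c(Cl)c(OCOC)c1 | intermediate
17 | [3-chloro-2,6-bis(methoxymethoxy)-4-methylphenyl]lithium | COCOc1cc(C)c(Cl)c(OCOC)c1[Li] | intermediate
18 | 2-allyl-4-chloro-1,3-bis(methoxymethoxy)-5-methylbenzene | COCOc1cc(C)c(Cl)c(OCOC)c1CC=C | intermediate
19 | (3E)-5-[3-chloro-2,6-bis(methoxymethoxy)-4-methylphenyl]-3-methyl-1-[(6R,7S,8S)-6,7,8-trimethyl-1,4-dioxaspiro[4.5]decan-7-yl]pent-3-en-2-one | COCOc1cc(C)c(Cl)c(OCOC)c1C/C=C(\C)C(=O)C[C@@]2(C)[C@@H](C)CCC3(OCCO3)[C@@H]2C | intermediate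
20 | (2S,3E)-5-[3-chloro-2,6-bis(methoxymethoxy)-4-methylphenyl]-3-methyl-1-[(6R,7S,8S)-6,7,8-trimethyl-1,4-dioxaspiro[4.5]decan-7-yl]pent-3-en-2-ol | COCOc1cc(C)c(Cl)c(OCOC)c1C/C=C(\C)[C@@H](O)C[C@@]2(C)[C@@H](C)CCC3(OCCO3)[C@@H]2C | intermediate
21 | (2R,3S,4S)-3-[(2S,3E)-5-(3-chloro-2,6-dihydroxy-4-methylphenyl)-2-hydroxy-3-methylpent-3-en-1-yl]-2,3,4-trimethylcyclohexan-1-one | Cc1cc(O)c(C/C=C(\C)[C@@H](O)C[C@@]2(C)[C@@H](C)CCC(=O)[C@@H]2C)c(O)c1Cl | intermediate
22 | 2-chloro-5-hydroxy-6-[(2E,4S)-4-hydroxy-3-methyl-5-[(1S,2R,6S)-1,2,6-trimethyl-3-oxocyclohexyl]pent-2-en-1-yl]-3-methylcyclohexa-2,5-diene-1,4-dione | CC1=C(Cl)C(=O)C(C/C=C(\C)[C@@H](O)C[C@@]2(C)[C@@H](C)CCC(=O)[C@@H]2C)=C(O)C1=O | target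

**Count and risks**

Total step count: 17. Longest linear sequence: 14 steps (steps 1 to 10 and 14 to 17); the arene branch is steps 11 to 13.

Step 6 is the most likely to fail. Hydrogen atom transfer to the hindered vinyl group, which sits next to the ketal carbon, may be slow. The C2 radical may also be reduced before it closes onto the crowded beta-carbon, so that simple hydrogenation to the ethyl ketal competes with cyclization. The fallback closes the ring by a polar instead of a radical path. It sets out from vinyl ketone 7: conjugate reduction with [(Ph3P)CuH]6 (toluene, −40 °C to 0 °C) generates the Z copper enolate, whose intramolecular Michael addition to the lactone should give (4aS,5R,8aS)-4a,5-dimethylhexahydro-1H-isochromene-3,6(4H,7H)-dione F1 through the same cis-fused chair arrangement. Ketalization of F1 with ethylene glycol and pyridinium p-toluenesulfonate (benzene, water separator) comes back to the route at 9.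

Step 5 is the second. Under TMSOTf the silyl glycol ether may add to the unsubstituted enone terminus, or the vinyl ketone may polymerize, before the ketal forms. The fallback keeps the enone masked until the ketal is in place. It sets out from beta-chloro ketone 6, isolated instead of being eliminated: ketalization with ethylene glycol and TsOH gives (5S)-5-{2-[2-(2-chloroethyl)-1,3-dioxolan-2-yl]ethyl}-4-methyl-5,6-dihydro-2H-pyran-2-one F2. Displacement of chloride with PhSeNa (from PhSeSePh and NaBH4, EtOH) gives (5S)-4-methyl-5-(2-{2-[2-(phenylselanyl)ethyl]-1,3-dioxolan-2-yl}ethyl)-5,6-dihydro-2H-pyran-2-one F3. Oxidation with H2O2 and syn-elimination of the selenoxide at room temperature comes back to the route at 8.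

Step 2 is the third. The enzyme may discriminate poorly between the enantiomers, because the stereocentre is one carbon away from the reacting hydroxyl group, or it may prefer the other enantiomer. The fallback separates the enantiomers by chromatography at the lactone stage instead. It sets out from 2: acryloyl chloride and Et3N give racemic 2-(2-bromoethyl)-3-methylbut-3-en-1-yl prop-2-enoate F4, and ring-closing metathesis as in step 3 gives racemic 5-(2-bromoethyl)-4-methyl-5,6-dihydro-2H-pyran-2-one F5. Preparative chromatography on a chiral stationary phase (supercritical CO2) delivers the (S)-enantiomer, which is compound 4.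

**Further compounds**

F1 | step 6 | (4aS,5R,8aS)-4a,5-dimethylhexahydro-1H-isochromene-3,6(4H,7H)-dione | O=C1C[C@@]2(C)[C@@H](CO1)CCC(=O)[C@@H]2C
F2 | step 5 | (5S)-5-{2-[2-(2-chloroethyl)-1,3-dioxolan-2-yl]ethyl}-4-methyl-5,6-dihydro-2H-pyran-2-one | O=C1OC[C@@H](CCC2(CCCl)OCCO2)C(C)=C1
F3 | step 5 | (5S)-4-methyl-5-(2-{2-[2-(phenylselanyl)ethyl]-1,3-dioxolan-2-yl}ethyl)-5,6-dihydro-2H-pyran-2-one | O=C1OC[C@@H](CCC2(CC[Se]c3ccccc3)OCCO2)C(C)=C1
F4 | step 2 | racemic 2-(2-bromoethyl)-3-methylbut-3-en-1-yl prop-2-enoate | C=CC(=O)OCC(CCBr)C(C)=C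
F5 | step 2 | racemic 5-(2-bromoethyl)-4-methyl-5,6-dihydro-2H-pyran-2-one | O=C1OCC(CCBr)C(C)=C1
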